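**Plan**
- Retrosynthesis: the bridge CH2 next to ring B is taken back to a ketone. Ring B is then cut at C1′–C6′ and C2′–C3′ into 2-(4-benzyloxybenzyl)furan and a ring-A ethynyl ketone. The ynone is cut at CO–C≡ (Weinreb amide plus ethynyl Grignard) and ring A at its two aryl–CH2 bonds (aryl dibromide plus benzylzinc).
- Enabling feature: ring B has the bridge on C1′, H on C2′, OH on C3′ and the 4-hydroxybenzyl group on C6′, para to the OH. C3′–C4′–C5′–C6′ with that oxygen and that benzyl group is a 2-benzylfuran (furan C5 = C3′, furan C2 = C6′). C1′–C2′ is a terminal alkyne whose activating carbonyl is the bridge carbon.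
- Forward: ring A is dressed first (mono-demethylation of 3,5-dimethoxyphenylacetic acid, benzylation, 2,6-dibromination, double Negishi benzylation). Its side chain becomes the ynone, ring B is built by furan Diels–Alder addition and acid opening of the oxygen bridge, and one hydrogenation removes the ketone oxygen and all benzyl groups.
- Stereochemistry: the target has no stereocentre. The two bridgehead centres of the cycloadduct are racemic and vanish on aromatisation.

Key step: step 9

Remark: the SMILES of cycloadduct 14 shows one enantiomer of the racemate; the relative configuration of its two bridgeheads is fixed by the bicycle.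

**Step 1**
Reactants: 1 2-(3,5-dimethoxyphenyl)acetic acid
Product: 2 2-(3-hydroxy-5-methoxyphenyl)acetic acid
Conditions: NaSEt (4 equiv), DMF, 140 °C; aq. HCl work-up
Reagents that add atoms: none
Why: Thiolate SN2 demethylation of an aryl methyl ether should stop after one methyl group, because the phenoxide then present makes the second ether oxygen a far poorer leaving group.

**Step 2**
Reactants: 2 2-(3-hydroxy-5-methoxyphenyl)acetic acid
Product: 3 benzyl 2-[3-(benzyloxy)-5-methoxyphenyl]acetate
Conditions: BnBr (2.4 equiv), K2CO3, DMF, 50 °C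
Reagents that add atoms: benzyl bromide, BrCc1ccccc1
Why: Williamson etherification of the phenoxide and O-alkylation of the carboxylate run under the same conditions and mask both acidic groups as benzyl derivatives.

**Step 3**
Reactants: 3 benzyl 2-[3-(benzyloxy)-5-methoxyphenyl]acetate
Product: 4 benzyl 2-[3-(benzyloxy)-2,6-dibromo-5-methoxyphenyl]acetate
Conditions: NBS (2.05 equiv), MeCN, 0 °C → rt, dark
Reagents that add atoms: N-bromosuccinimide, O=C1CCC(=O)N1Br
Why: Electrophilic aromatic bromination should go to C2 and C6, each para to one alkoxy group and ortho to the other, before the more crowded C4 between the two ethers, as is usual for 3,5-dialkoxybenzyl systems.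

**Step 4**
Reactants: 5 4-(benzyloxy)benzyl chloride
Product: 6 [4-(benzyloxy)benzyl]zinc chloride (titrated THF solution, LiCl complex)
Conditions: Zn dust (1.5 equiv; activated with BrCH2CH2Br, Me3SiCl), LiCl, THF, 25 °C
Reagents that add atoms: zinc, [Zn]
Why: Direct insertion of LiCl-activated zinc into a benzylic C–Cl bond gives a benzylzinc chloride that tolerates aryl benzyl ethers and, in the next step, esters.

**Step 5**
Reactants: 4 benzyl 2-[3-(benzyloxy)-2,6-dibromo-5-methoxyphenyl]acetate; 6 [4-(benzyloxy)benzyl]zinc chloride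
Product: 7 benzyl 2-{3-(benzyloxy)-2,6-bis[4-(benzyloxy)benzyl]-5-methoxyphenyl}acetate
Conditions: 6 (3 equiv), Pd(OAc)2 (5 mol %), SPhos (10 mol %), THF, 25 → 50 °C
Reagents that add atoms: none
Why: Twofold Negishi sp2–sp3 cross-coupling, in which the bulky electron-rich biarylphosphine promotes oxidative addition into the hindered C–Br bonds and the benzylzinc reagent is too weakly basic to touch the ester α-CH2.

**Step 6**
Reactants: 7 benzyl 2-{3-(benzyloxy)-2,6-bis[4-(benzyloxy)benzyl]-5-methoxyphenyl}acetate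
Product: 8 2-{3-(benzyloxy)-2,6-bis[4-(benzyloxy)benzyl]-5-methoxyphenyl}-N-methoxy-N-methylacetamide
Conditions: MeNH(OMe)·HCl (1.5 equiv), iPrMgCl (3 equiv), THF, −20 → 0 °C
Reagents that add atoms: N,O-dimethylhydroxylamine hydrochloride, CNOC.Cl
Why: Aminolysis of the ester by the chloromagnesium amide of N,O-dimethylhydroxylamine gives the Weinreb amide in one operation, so no ester cleavage that would endanger the benzyl ethers is needed.

**Step 7**
Reactants: 8 2-{3-(benzyloxy)-2,6-bis[4-(benzyloxy)benzyl]-5-methoxyphenyl}-N-methoxy-N-methylacetamide; 9 ethynylmagnesium bromide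
Product: 10 1-{3-(benzyloxy)-2,6-bis[4-(benzyloxy)benzyl]-5-methoxyphenyl}but-3-yn-2-one
Conditions: 9 (0.5 M in THF, 2.5 equiv), THF, 0 °C; inverse quench into cold aq. NaHSO4
Reagents that add atoms: none
Why: Weinreb ketone synthesis, in which the chelated tetrahedral adduct prevents over-addition and the cold acidic quench keeps the released N,O-dimethylhydroxylamine protonated so that it cannot add to the terminal ynone.

**Step 8**
Reactants: 11 furan; 5 4-(benzyloxy)benzyl chloride
Product: 13 2-[4-(benzyloxy)benzyl]furan, via 2-furyllithium 12 (not isolated)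
Conditions: 11 (3 equiv), n-BuLi (1.3 equiv), THF, −20 → 0 °C; then 5 (1 equiv), −40 °C → rt
Reagents that add atoms: n-butyllithium, [Li]CCCC (its lithium stays only in intermediate 12)
Why: α-Lithiation of furan followed by SN2 alkylation with an activated benzylic chloride, with furan in excess to suppress dilithiation.

**Step 9**
Reactants: 10 1-{3-(benzyloxy)-2,6-bis[4-(benzyloxy)benzyl]-5-methoxyphenyl}but-3-yn-2-one; 13 2-[4-(benzyloxy)benzyl]furan
Product: 15 2-{3-(benzyloxy)-2,6-bis[4-(benzyloxy)benzyl]-5-methoxyphenyl}-1-{2-[4-(benzyloxy)benzyl]-5-hydroxyphenyl}ethan-1-one, via oxanorbornadiene 14 (not isolated)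
Conditions: 13 (1.5 equiv), toluene (2 M), 60 °C; then CH2Cl2, BF3·OEt2 (0.5 equiv), −40 → 0 °C
Reagents that add atoms: none
Why: Thermal [4+2] cycloaddition of the 2-alkylfuran (diene) with the terminal ynone (dienophile) forms C2′–C3′ and C1′–C6′ in one intermolecular, concerted but asynchronous event that closes the six-membered carbocycle of ring B as the oxygen-bridged diene 14. BF3·OEt2 should then ionise the C–O bond at the benzyl-bearing bridgehead to a tertiary, doubly allylic cation whose charge lies on C6′, C2′ and C4′ and never on the acyl-bearing C1′; a 1,2-hydride shift from the other bridgehead gives the protonated cyclohexadienone, which tautomerises to the phenol with its oxygen on C3′. The closest known reaction types are the Diels–Alder addition of 2-alkylfurans to propiolates and butynone and the acid-induced isomerisation of 7-oxanorbornadienes to phenols, which gives 5-hydroxy-2-alkylaryl carbonyl compounds. No stereocentre survives, since the two bridgehead centres of racemic 14 are locked relative to each other by the bicycle and are erased on aromatisation. Two regiochemical choices are needed and both rest on the substrates: the unsubstituted furan C5, which has the larger HOMO coefficient, bonds to the ynone β-CH and so places the acyl group next to the benzyl-bearing carbon, and the tertiary bridgehead ionises in preference to the secondary one. The cycloaddition is run without acid and the opening with a sub-stoichiometric Lewis acid at low temperature so that the benzyl ethers, the enolisable CH2 and the electron-rich ring A are spared.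

**Step 10**
Reactants: 15 2-{3-(benzyloxy)-2,6-bis[4-(benzyloxy)benzyl]-5-methoxyphenyl}-1-{2-[4-(benzyloxy)benzyl]-5-hydroxyphenyl}ethan-1-one
Product: 16 2,4-bis(4-hydroxybenzyl)-3-{2-[5-hydroxy-2-(4-hydroxybenzyl)phenyl]ethyl}-5-methoxyphenol (target)
Conditions: H2 (4 atm), 10% Pd/C, THF/MeOH/AcOH, HCl (0.2 equiv), 45 °C
Reagents that add atoms: none
Why: Heterogeneous catalytic hydrogenation should cleave the four O-benzyl ethers by hydrogenolysis and, with acid assistance, reduce the aryl ketone to CH2 through the benzylic alcohol (or the stilbene formed from it by dehydration), while the diarylmethane C–C bonds and the methyl ether stay intact.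

**Compound list**
1 | 2-(3,5-dimethoxyphenyl)acetic acid | COc1cc(CC(=O)O)cc(OC)c1 | starting material
2 | 2-(3-hydroxy-5-methoxyphenyl)acetic acid | COc1cc(O)cc(CC(=O)O)c1 | intermediate
3 | benzyl 2-[3-(benzyloxy)-5-methoxyphenyl]acetate | COc1cc(OCc2ccccc2)cc(CC(=O)OCc2ccccc2)c1 | intermediate
4 | benzyl 2-[3-(benzyloxy)-2,6-dibromo-5-methoxyphenyl]acetate | COc1cc(OCc2ccccc2)c(Br)c(CC(=O)OCc2ccccc2)c1Br | intermediate
5 | 4-(benzyloxy)benzyl chloride | ClCc1ccc(OCc2ccccc2)cc1 | starting material
6 | [4-(benzyloxy)benzyl]zinc chloride | Cl[Zn]Cc1ccc(OCc2ccccc2)cc1 | intermediate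
7 | benzyl 2-{3-(benzyloxy)-2,6-bis[4-(benzyloxy)benzyl]-5-methoxyphenyl}acetate | COc1cc(OCc2ccccc2)c(Cc2ccc(OCc3ccccc3)cc2)c(CC(=O)OCc2ccccc2)c1Cc1ccc(OCc2ccccc2)cc1 | intermediate
8 | 2-{3-(benzyloxy)-2,6-bis[4-(benzyloxy)benzyl]-5-methoxyphenyl}-N-methoxy-N-methylacetamide | COc1cc(OCc2ccccc2)c(Cc2ccc(OCc3ccccc3)cc2)c(CC(=O)N(C)OC)c1Cc1ccc(OCc2ccccc2)cc1 | intermediate
9 | ethynylmagnesium bromide | C#C[Mg]Br | starting material
10 | 1-{3-(benzyloxy)-2,6-bis[4-(benzyloxy)benzyl]-5-methoxyphenyl}but-3-yn-2-one | C#CC(=O)Cc1c(Cc2ccc(OCc3ccccc3)cc2)c(OCc2ccccc2)cc(OC)c1Cc1ccc(OCc2ccccc2)cc1 | intermediate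
11 | furan | c1ccoc1 | starting material
12 | 2-furyllithium | [Li]c1ccco1 | intermediate
13 | 2-[4-(benzyloxy)benzyl]furan | c1coc(Cc2ccc(OCc3ccccc3)cc2)c1 | intermediate
14 | rac-1-{1-[4-(benzyloxy)benzyl]-7-oxabicyclo[2.2.1]hepta-2,5-dien-2-yl}-2-{3-(benzyloxy)-2,6-bis[4-(benzyloxy)benzyl]-5-methoxyphenyl}ethan-1-one | O=C(Cc1c(Cc2ccc(OCc3ccccc3)cc2)c(OCc2ccccc2)cc(OC)c1Cc1ccc(OCc2ccccc2)cc1)C1=C[C@@H]2C=C[C@@]1(Cc1ccc(OCc3ccccc3)cc1)O2 | intermediate
15 | 2-{3-(benzyloxy)-2,6-bis[4-(benzyloxy)benzyl]-5-methoxyphenyl}-1-{2-[4-(benzyloxy)benzyl]-5-hydroxyphenyl}ethan-1-one | O=C(Cc1c(Cc2ccc(OCc3ccccc3)cc2)c(OCc2ccccc2)cc(OC)c1Cc1ccc(OCc2ccccc2)cc1)c1cc(O)ccc1Cc1ccc(OCc2ccccc2)cc1 | intermediate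
16 | 2,4-bis(4-hydroxybenzyl)-3-{2-[5-hydroxy-2-(4-hydroxybenzyl)phenyl]ethyl}-5-methoxyphenol | COc1cc(O)c(Cc2ccc(O)cc2)c(CCc2cc(O)ccc2Cc2ccc(O)cc2)c1Cc1ccc(O)cc1 | target

**Step count and risks**
Total step count: 10. Longest linear sequence: 8 steps (steps 1, 2, 3, 5, 6, 7, 9, 10).

Steps most likely to fail:

1. Step 9. The bimolecular cycloaddition may be too slow to outrun self-condensation of the enolisable terminal ynone, the furan may add in the reverse orientation, or the cation formed on bridge opening may be intercepted before the hydride shift. The fallback sets out from Weinreb amide 8 and comes back at 16; it gives up the cycloaddition and brings ring B in ready-made. Commercial 4-(benzyloxy)-2-bromobenzaldehyde and 4-(benzyloxy)phenylmagnesium bromide (THF, 0 °C) should give racemic [4-(benzyloxy)-2-bromophenyl][4-(benzyloxy)phenyl]methanol F1. Ionic hydrogenation (Et3SiH, CF3CO2H, CH2Cl2, 0 °C) should give 4-(benzyloxy)-1-[4-(benzyloxy)benzyl]-2-bromobenzene F2. Bromine–lithium exchange (n-BuLi, THF, −78 °C), transmetalation with MgBr2·OEt2 and acylation by 8 should give 1-{5-(benzyloxy)-2-[4-(benzyloxy)benzyl]phenyl}-2-{3-(benzyloxy)-2,6-bis[4-(benzyloxy)benzyl]-5-methoxyphenyl}ethan-1-one F3. F3 is the O-benzyl ether of 15, and the conditions of step 10 should convert it into 16.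

2. Step 5. The second oxidative addition into the doubly ortho-substituted, electron-rich C–Br bond may stall, and the benzylzinc reagent may be lost to homocoupling and protonation. The fallback sets out from 3 and comes back at 7 with the polarity of the coupling reversed. Twofold Blanc chloromethylation of 3 (paraformaldehyde, HCl in dioxane/AcOH, rt), directed to the same two ring positions as the bromination, should give benzyl 2-[3-(benzyloxy)-2,6-bis(chloromethyl)-5-methoxyphenyl]acetate F4. Twofold Suzuki–Miyaura coupling of its unhindered benzylic C–Cl bonds with commercial 4-(benzyloxy)phenylboronic acid (Pd(PPh3)4, K3PO4, toluene/H2O, 80 °C) should then give 7.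

3. Step 10. C–O hydrogenolysis at the hindered aryl ketone may stall after the benzyl ethers have gone, leaving ketone or benzylic alcohol. The fallback sets out from 15 and comes back at 16, removing the oxygen before the hydrogenation. Reduction with NaBH4 (THF/MeOH, 0 °C) should give racemic 4-[4-(benzyloxy)benzyl]-3-(2-{3-(benzyloxy)-2,6-bis[4-(benzyloxy)benzyl]-5-methoxyphenyl}-1-hydroxyethyl)phenol F5. Acid-catalysed dehydration (TsOH, toluene, 80 °C) should give 4-[4-(benzyloxy)benzyl]-3-[(E)-2-{3-(benzyloxy)-2,6-bis[4-(benzyloxy)benzyl]-5-methoxyphenyl}ethenyl]phenol F6. Hydrogenation under neutral conditions (H2, 10% Pd/C, EtOAc/MeOH, rt) should saturate the alkene and cleave the benzyl ethers to give 16.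

**Further compounds**
F1 | step 9 | [4-(benzyloxy)-2-bromophenyl][4-(benzyloxy)phenyl]methanol (racemic) | OC(c1ccc(OCc2ccccc2)cc1)c1ccc(OCc2ccccc2)cc1Br
F2 | step 9 | 4-(benzyloxy)-1-[4-(benzyloxy)benzyl]-2-bromobenzene | Brc1cc(OCc2ccccc2)ccc1Cc1ccc(OCc2ccccc2)cc1
F3 | step 9 | 1-{5-(benzyloxy)-2-[4-(benzyloxy)benzyl]phenyl}-2-{3-(benzyloxy)-2,6-bis[4-(benzyloxy)benzyl]-5-methoxyphenyl}ethan-1-one | O=C(Cc1c(Cc2ccc(OCc3ccccc3)cc2)c(OCc2ccccc2)cc(OC)c1Cc1ccc(OCc2ccccc2)cc1)c1cc(OCc2ccccc2)ccc1Cc1ccc(OCc2ccccc2)cc1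
F4 | step 5 | benzyl 2-[3-(benzyloxy)-2,6-bis(chloromethyl)-5-methoxyphenyl]acetate | COc1cc(OCc2ccccc2)c(CCl)c(CC(=O)OCc2ccccc2)c1CCl
F5 | step 10 | 4-[4-(benzyloxy)benzyl]-3-(2-{3-(benzyloxy)-2,6-bis[4-(benzyloxy)benzyl]-5-methoxyphenyl}-1-hydroxyethyl)phenol (racemic) | OC(Cc1c(Cc2ccc(OCc3ccccc3)cc2)c(OCc2ccccc2)cc(OC)c1Cc1ccc(OCc2ccccc2)cc1)c1cc(O)ccc1Cc1ccc(OCc2ccccc2)cc1
F6 | step 10 | 4-[4-(benzyloxy)benzyl]-3-[(E)-2-{3-(benzyloxy)-2,6-bis[4-(benzyloxy)benzyl]-5-methoxyphenyl}ethenyl]phenol | Oc1ccc(Cc2ccc(OCc3ccccc3)cc2)c(/C=C/c2c(Cc3ccc(OCc4ccccc4)cc3)c(OCc3ccccc3)cc(OC)c2Cc2ccc(OCc3ccccc3)cc2)c1
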